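In a one-step world every bit of starting material you lose would reappear as product, so the two columns you read would always sum to the charge; in these runs they do not, and that sum is the thing to watch.

| flask | starting material | reagent in the second phase | protic impurity | remark | time | volume of the second phase over the first |
|---|---|---|---|---|---|---|
| theta | 10 mM | 2.5 equiv | 1.3 mM | run made earlier |  |  |
| alpha | 10 mM | 2.5 equiv | 3 mM | run made earlier |  |  |
| flask | 10 mM | 2.50 equiv | 2.00 mM |  | 10 min | 2.0 |

| run | time / min | product / % | starting material / % |
|---|---|---|---|
| theta | 2.00 | 33 | 65 |
| theta | 4.00 | 61 | 34 |
| theta | 6.00 | 80 | 10 |
| theta | 8.00 | 83 | 7 |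
| theta | 10.0 | 89 | 5 |
| theta | 12.0 | 89 | 1 |
| alpha | 1.00 | 11 | 75 |
| alpha | 1.50 | 21 | 65 |
| alpha | 2.50 | 37 | 50 |
| alpha | 4.00 | 60 | 23 |
| alpha | 8.00 | 77 | 4 |
| alpha | 12.0 | 80 | 0 |

(scatter of a reading: 2 percentage points)

- in the second phase: reagent in the second phase; everything else is in the first
- charges count per volume of the first phase; a concentration in a rate is the amount of a species over the volume of its own phase; every rate counts per litre of the first phase
- the earlier runs hold the two phases in the same ratio of volumes as the flask asked about

- the product standing at 10 min, as a percentage of the starting material charged
- part of the starting material charged that has reacted at 10 min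

In the first instants the alpha run, with 30.0% of the charge as protic impurity, is 14 percentage points short at 1.00 min, a gap wider than the 2 points of the theta run, with 13.0%, at 2.00 min. In the middle, product reads 61% and 60% at 4.00 min, so that column does not tell the runs apart, and you keep your eye on the sum. At the end, 12.0 min, starting material reads 1% in theta and 0% in alpha, and the gaps read 10 points and 20 points.

Dividing each final gap by the impurity charged gives 0.769 and 0.667, nearly constant within a scatter of 2 points per reading, so I freeze the pooled value 0.698, the quench share: the fraction of the charge missing at the end for each fraction of the charge added as impurity. For the flask, with 20.0% impurity, my reckoning has 14.0% missing, so I estimate product near 86.0%, less whatever is still unreacted.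

The forecast, which holds that the impurity “takes starting material off to a side fate”, gives 84% of product (80.5% to 87%) and 97% reacted (94.5% to 99%).

The flask gives 84.9% of product and 97.4% reacted, both inside those ranges.

    starting material + protic impurity → quenched substrate (k = 0.520 M⁻¹ s⁻¹)
    reagent in the reaction phase ⇌ reagent in the second phase, rate k2*([reagent in the reaction phase] - [reagent in the second phase]/K2) per volume of the first phase (partition coefficient = 0.401, kL = 0.00255 s⁻¹)
    starting material + reagent in the reaction phase → product (k = 1.57 M⁻¹ s⁻¹)
    reagent in the reaction phase ⇌ dormant form (K = 2.30, k = 0.00435 s⁻¹)

In the flask, product stands short of the charge through the quench of starting material by protic impurity and the transfer bottleneck acting together: without the quench it reaches 95.5%, without the bottleneck 94.0%. The flask holds 12.6% as quenched substrate, a share of 0.629. Charged with 0.80 mM of impurity instead, the same flask stands at 91.1% of product, above the forecast's high end of 87%. There the quench share gives 5.58% of the charge quenched, and that flask holds 5.27%.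

The data stem from a simulated flask with made-up constants; scatter was added.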